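**Retrosynthetic overview**

- The target comes from hydrogenolysis of its 3'-O-benzyl ether, which comes from sulfation of 3'-O-benzylquercetin at O3, O4' and O7 (O5–H, chelated to the C4 carbonyl, stays free), which comes from acid removal of one tert-butyl and two MOM groups.
- Feature the plan rests on: ring A carries two meta oxygens that must differ, O5 (free OH peri to C4=O) and O7 (sulfate). A ketene/ynol ether benzannulation makes O5 from the ketene carbonyl and O7 from the ynol ether oxygen, so they differ from the moment ring A exists.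
- Ring A (C4a, C5, C6, C7, C8, C8a) is therefore built last, on a finished ring C that already carries ring B: C8–C8a (Wolff shift), C5–C6 and C7–C8 ([2+2]), C4a–C5 (6π closure).
- The diazoacetyl pyranone comes from kojic acid (ring C with O3 and C4=O; its CH2OH carbon becomes C5) and a ring B pinacol boronate, joined by Suzuki coupling at the brominated enol carbon (future C2). The boronate comes from 5-bromo-2-hydroxybenzaldehyde, whose CHO becomes O3' so that O3' (Bn) and O4' (MOM) are distinct.
- Ring order: rings B and C are bought; ring A is the only ring made.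

Key step: step 12

Remark (assumption): the sulfate monoesters are named and drawn as neutral hydrogen sulfates. They would be handled as ammonium or sodium salts, and the free acid of the target is released only in the work-up of the last step (acid-form cation-exchange resin, cold), because aryl hydrogen sulfates hydrolyse under their own acidity.

**Route**

Step 1
Reactants: 1 kojic acid (5-hydroxy-2-(hydroxymethyl)-4H-pyran-4-one)
Product: 2 2-bromo-3-hydroxy-6-(hydroxymethyl)-4H-pyran-4-one (6-bromokojic acid)
Conditions: NBS (1.05 equiv), DMF, 0 °C to rt, dark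
Reagents that add atoms: N-bromosuccinimide, O=C1CCC(=O)N1Br
Why: Electrophilic bromination of the enol; the ring carbon ortho to the enolic OH (C6 of kojic acid) is the only enol-activated position and is the usual site of electrophilic substitution in kojic acid.

Step 2
Reactants: 2 2-bromo-3-hydroxy-6-(hydroxymethyl)-4H-pyran-4-one
Product: 3 2-bromo-6-(hydroxymethyl)-3-(methoxymethoxy)-4H-pyran-4-one
Conditions: MOMCl (1.05 equiv), K2CO3 (1.0 equiv), acetone, 0 °C
Reagents that add atoms: chloromethyl methyl ether, COCCl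
Why: Williamson-type O-alkylation; K2CO3 deprotonates only the acidic enolic OH (a vinylogous acid), so the primary alcohol should stay free.

Step 3
Reactants: 4 5-bromo-2-hydroxybenzaldehyde
Product: 5 5-bromo-2-(methoxymethoxy)benzaldehyde
Conditions: MOMCl, iPr2NEt, CH2Cl2, 0 °C to rt
Reagents that add atoms: chloromethyl methyl ether, COCCl
Why: O-alkylation of the phenol as its MOM acetal; this oxygen becomes O4' and is now marked as the one to be freed by acid.

Step 4
Reactants: 5 5-bromo-2-(methoxymethoxy)benzaldehyde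
Product: 7 5-bromo-2-(methoxymethoxy)phenol, via aryl formate 6 (not isolated)
Conditions: mCPBA, CH2Cl2, 0 °C to rt; then K2CO3 (cat.), MeOH, rt
Reagents that add atoms: 3-chloroperoxybenzoic acid, O=C(OO)c1cccc(Cl)c1
Why: Baeyer–Villiger (Dakin-type) oxidation; the ortho-alkoxy group makes the aryl group migrate in the Criegee intermediate to give the formate, which methanolysis turns into the phenol (future O3').

Step 5
Reactants: 7 5-bromo-2-(methoxymethoxy)phenol
Product: 8 2-(benzyloxy)-4-bromo-1-(methoxymethoxy)benzene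
Conditions: BnBr, K2CO3, DMF, rt
Reagents that add atoms: benzyl bromide, BrCc1ccccc1
Why: Williamson ether synthesis on the only free phenol, so O3' carries benzyl and O4' carries MOM without ambiguity.

Step 6
Reactants: 8 2-(benzyloxy)-4-bromo-1-(methoxymethoxy)benzene
Product: 9 2-[3-(benzyloxy)-4-(methoxymethoxy)phenyl]-4,4,5,5-tetramethyl-1,3,2-dioxaborolane
Conditions: B2pin2, Pd(dppf)Cl2 (3 mol %), KOAc, 1,4-dioxane, 85 °C
Reagents that add atoms: bis(pinacolato)diboron, CC1(C)OB(OC1(C)C)B1OC(C)(C)C(C)(C)O1
Why: Miyaura borylation of an electron-rich aryl bromide; the neutral conditions leave the MOM and benzyl ethers untouched.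

Step 7
Reactants: 3 2-bromo-6-(hydroxymethyl)-3-(methoxymethoxy)-4H-pyran-4-one; 9 2-[3-(benzyloxy)-4-(methoxymethoxy)phenyl]-4,4,5,5-tetramethyl-1,3,2-dioxaborolane
Product: 10 2-[3-(benzyloxy)-4-(methoxymethoxy)phenyl]-6-(hydroxymethyl)-3-(methoxymethoxy)-4H-pyran-4-one
Conditions: Pd(PPh3)4 (5 mol %), K2CO3, 1,4-dioxane/H2O (4:1), 80 °C
Reagents that add atoms: none
Why: Suzuki–Miyaura coupling; the C–Br bond sits at the β-carbon of the pyranone enone (a vinylogous acyl bromide), so oxidative addition should be easy and the free primary alcohol is tolerated.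

Step 8
Reactants: 10 2-[3-(benzyloxy)-4-(methoxymethoxy)phenyl]-6-(hydroxymethyl)-3-(methoxymethoxy)-4H-pyran-4-one
Product: 11 6-[3-(benzyloxy)-4-(methoxymethoxy)phenyl]-5-(methoxymethoxy)-4-oxo-4H-pyran-2-carboxylic acid
Conditions: TEMPO (20 mol %), PhI(OAc)2 (2.5 equiv), MeCN/H2O (1:1), rt
Reagents that add atoms: water, O
Why: Oxoammonium (TEMPO) oxidation of the primary alcohol through the aldehyde hydrate to the acid; the medium is only weakly acidic (acetic acid), so both MOM acetals should survive where chromic acid would not.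

Step 9
Reactants: 11 6-[3-(benzyloxy)-4-(methoxymethoxy)phenyl]-5-(methoxymethoxy)-4-oxo-4H-pyran-2-carboxylic acid
Product: 13 2-[3-(benzyloxy)-4-(methoxymethoxy)phenyl]-6-(diazoacetyl)-3-(methoxymethoxy)-4H-pyran-4-one, via mixed anhydride 12 (not isolated)
Conditions: iBuOCOCl, N-methylmorpholine, THF, −15 °C; then CH2N2 (excess), Et2O, −15 to 0 °C
Reagents that add atoms: diazomethane, C=[N+]=[N-]
Why: Acylation of diazomethane by a mixed carbonic anhydride (first stage of an Arndt–Eistert sequence); no HCl is generated, which protects the MOM acetals.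

Step 10
Reactants: 14 trichloroethylene
Product: 16 (E)-1,2-dichlorovinyl tert-butyl ether, via dichloroacetylene 15 (not isolated)
Conditions: KOtBu (1.2 equiv), THF, −50 °C to rt
Reagents that add atoms: potassium tert-butoxide, CC(C)(C)[O-].[K+]
Why: Elimination–addition; tert-butoxide dehydrochlorinates trichloroethylene to dichloroacetylene, which stays in solution and takes up tert-butoxide/tert-butanol by anti addition to give the (E)-dichlorovinyl ether.

Step 11
Reactants: 16 (E)-1,2-dichlorovinyl tert-butyl ether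
Product: 19 tert-butyl ethynyl ether, via chloroalkynyl ether 17 (not isolated), via lithium acetylide 18 (not isolated)
Conditions: n-BuLi (2.3 equiv), Et2O, −78 to −40 °C; then MeOH, −78 °C; cold work-up, kept and used as a cold titrated solution
Reagents that add atoms: none
Why: Base-induced elimination of HCl gives the chloroalkynyl ether, chlorine–lithium exchange gives the lithium alkoxyacetylide, and protonation gives the terminal ynol ether; it must be kept cold because tert-butyl ynol ethers lose isobutene by a retro-ene reaction on warming.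

Step 12
Reactants: 13 2-[3-(benzyloxy)-4-(methoxymethoxy)phenyl]-6-(diazoacetyl)-3-(methoxymethoxy)-4H-pyran-4-one; 19 tert-butyl ethynyl ether
Product: 24 2-[3-(benzyloxy)-4-(methoxymethoxy)phenyl]-7-tert-butoxy-5-hydroxy-3-(methoxymethoxy)-4H-chromen-4-one, via pyranyl ketene 20 (not isolated), via tert-butoxycyclobutenone 21 (not isolated), via dienylketene 22 (not isolated), via keto tautomer 23 (not isolated)
Conditions: 19 (4 equiv), hν (blue LEDs, 440 nm), ClCH2CH2Cl, 10 °C; then excess 19 removed in vacuum at ≤20 °C, PhMe, 80 °C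
Reagents that add atoms: none
Why: Excitation of the diazo n→π* band expels N2 and pyranone C6 shifts to the diazo carbon (Wolff rearrangement, bond C8–C8a) to give ketene 20, whose carbonyl carbon is attacked by the CH terminus of ynol ether 19 so that the [2+2] closes to 3-tert-butoxy-4-pyranylcyclobutenone 21 (bonds C5–C6 and C7–C8). On warming, 21 opens by 4π electrocyclic cleavage of C5–C8 to dienylketene 22, whose ketene carbon closes onto pyranone C5 (bond C4a–C5) to give cyclohexadienone 23, which enolises to phenol 24. The closest known reaction is the Danheiser benzannulation in its diazoketone form, which is established for α,β-unsaturated and heteroaryl diazomethyl ketones with alkoxy- and siloxyacetylenes; here the C5=C6 bond of the γ-pyrone is the vinyl part. Ring A closes by a thermal 6π electrocyclisation of the dienylketene isomer that has ketene and pyranyl cis, and the reversible 4π opening lets the unreactive isomer drain through it. No stereocentre is formed. The step needs O5 and O7 to be placed correctly and differently, which the polarity of the [2+2] secures (nucleophilic ynol CH to ketene carbon, so the ketene oxygen becomes the free 5-OH and the ynol oxygen the 7-OtBu), and the closure has only pyranone C5 available; 440 nm light is chosen so that only the diazo group absorbs, and excess 19 is removed before heating so that it cannot fragment to ketene.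

Step 13
Reactants: 24 2-[3-(benzyloxy)-4-(methoxymethoxy)phenyl]-7-tert-butoxy-5-hydroxy-3-(methoxymethoxy)-4H-chromen-4-one
Product: 25 2-[3-(benzyloxy)-4-hydroxyphenyl]-3,5,7-trihydroxy-4H-chromen-4-one (3'-O-benzylquercetin)
Conditions: HCl (3 M in MeOH), THF, 50 °C
Reagents that add atoms: none
Why: Acid-catalysed cleavage of the aryl tert-butyl ether (E1) and acetal exchange of both MOM ethers with methanol, which also traps the methoxymethyl cation away from the nucleophilic ring A; the benzyl ether is stable to these conditions.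

Step 14
Reactants: 25 3'-O-benzylquercetin
Product: 26 3'-O-benzylquercetin 3,4',7-tris(hydrogen sulfate)
Conditions: SO3·NMe3 (8 equiv), Et3N, DMF, 60 °C; Sephadex LH-20 (MeOH), isolated as the ammonium salt
Reagents that add atoms: sulfur trioxide–trimethylamine complex, C[N+](C)(C)S(=O)(=O)[O-]
Why: O-sulfation of phenols with an SO3–amine complex; the 7-, 4'- and 3-OH react, while the 5-OH, held in a six-membered hydrogen bond to the C4 carbonyl, is the least reactive hydroxyl of a flavonol and should stay free, and O3' is blocked as its benzyl ether.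

Step 15
Reactants: 26 3'-O-benzylquercetin 3,4',7-tris(hydrogen sulfate)
Product: 27 quercetin 3,4',7-tris(hydrogen sulfate) (target)
Conditions: H2 (1 atm), 10% Pd/C, MeOH/H2O, rt; then Dowex 50W (H+ form), H2O, 0 °C, freeze-drying
Reagents that add atoms: none
Why: Hydrogenolysis of the benzyl ether at neutral pH, under which aryl sulfate salts and the flavonol C2=C3 bond should be inert; the free acid is released only at the end and in the cold.

**Compound list**

1 | kojic acid (5-hydroxy-2-(hydroxymethyl)-4H-pyran-4-one) | O=c1cc(CO)occ1O | starting material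
2 | 2-bromo-3-hydroxy-6-(hydroxymethyl)-4H-pyran-4-one | O=c1cc(CO)oc(Br)c1O | intermediate
3 | 2-bromo-6-(hydroxymethyl)-3-(methoxymethoxy)-4H-pyran-4-one | O=c1cc(CO)oc(Br)c1OCOC | intermediate
4 | 5-bromo-2-hydroxybenzaldehyde | O=Cc1cc(Br)ccc1O | starting material
5 | 5-bromo-2-(methoxymethoxy)benzaldehyde | O=Cc1cc(Br)ccc1OCOC | intermediate
6 | 5-bromo-2-(methoxymethoxy)phenyl formate (not isolated) | O=COc1cc(Br)ccc1OCOC | intermediate
7 | 5-bromo-2-(methoxymethoxy)phenol | Oc1cc(Br)ccc1OCOC | intermediate
8 | 2-(benzyloxy)-4-bromo-1-(methoxymethoxy)benzene | COCOc1ccc(Br)cc1OCc1ccccc1 | intermediate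
9 | 2-[3-(benzyloxy)-4-(methoxymethoxy)phenyl]-4,4,5,5-tetramethyl-1,3,2-dioxaborolane | COCOc1ccc(B2OC(C)(C)C(C)(C)O2)cc1OCc1ccccc1 | intermediate
10 | 2-[3-(benzyloxy)-4-(methoxymethoxy)phenyl]-6-(hydroxymethyl)-3-(methoxymethoxy)-4H-pyran-4-one | O=c1cc(CO)oc(-c2ccc(OCOC)c(OCc3ccccc3)c2)c1OCOC | intermediate
11 | 6-[3-(benzyloxy)-4-(methoxymethoxy)phenyl]-5-(methoxymethoxy)-4-oxo-4H-pyran-2-carboxylic acid | O=C(O)c1cc(=O)c(OCOC)c(-c2ccc(OCOC)c(OCc3ccccc3)c2)o1 | intermediate
12 | mixed anhydride of 11 with isobutyl carbonic acid (not isolated) | CC(C)COC(=O)OC(=O)c1cc(=O)c(OCOC)c(-c2ccc(OCOC)c(OCc3ccccc3)c2)o1 | intermediate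
13 | 2-[3-(benzyloxy)-4-(methoxymethoxy)phenyl]-6-(diazoacetyl)-3-(methoxymethoxy)-4H-pyran-4-one | [N-]=[N+]=CC(=O)c1cc(=O)c(OCOC)c(-c2ccc(OCOC)c(OCc3ccccc3)c2)o1 | intermediate
14 | trichloroethylene | ClC=C(Cl)Cl | starting material
15 | dichloroacetylene (not isolated, kept in solution) | ClC#CCl | intermediate
16 | (E)-1,2-dichlorovinyl tert-butyl ether | Cl/C=C(/Cl)OC(C)(C)C | intermediate
17 | 1-tert-butoxy-2-chloroacetylene (not isolated) | ClC#COC(C)(C)C | intermediate
18 | lithium tert-butoxyacetylide (not isolated) | [Li]C#COC(C)(C)C | intermediate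
19 | tert-butyl ethynyl ether | C#COC(C)(C)C | intermediate
20 | pyranyl ketene, 2-{6-[3-(benzyloxy)-4-(methoxymethoxy)phenyl]-5-(methoxymethoxy)-4-oxo-4H-pyran-2-yl}ethenone (not isolated) | O=C=Cc1cc(=O)c(OCOC)c(-c2ccc(OCOC)c(OCc3ccccc3)c2)o1 | intermediate
21 | racemic 3-tert-butoxy-4-{6-[3-(benzyloxy)-4-(methoxymethoxy)phenyl]-5-(methoxymethoxy)-4-oxo-4H-pyran-2-yl}cyclobut-2-en-1-one (not isolated) | O=C1C=C(OC(C)(C)C)C1c1cc(=O)c(OCOC)c(-c2ccc(OCOC)c(OCc3ccccc3)c2)o1 | intermediate
22 | dienylketene, ketene and pyranyl cis on the C7=C8 bond (not isolated) | O=C=C/C(OC(C)(C)C)=C\c1cc(=O)c(OCOC)c(-c2ccc(OCOC)c(OCc3ccccc3)c2)o1 | intermediate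
23 | racemic 4aH-chromene-4,5-dione keto tautomer of 24 (not isolated) | O=C1C=C(OC(C)(C)C)C=C2OC(-c3ccc(OCOC)c(OCc4ccccc4)c3)=C(OCOC)C(=O)C12 | intermediate
24 | 2-[3-(benzyloxy)-4-(methoxymethoxy)phenyl]-7-tert-butoxy-5-hydroxy-3-(methoxymethoxy)-4H-chromen-4-one | O=c1c(OCOC)c(-c2ccc(OCOC)c(OCc3ccccc3)c2)oc2cc(OC(C)(C)C)cc(O)c12 | intermediate
25 | 2-[3-(benzyloxy)-4-hydroxyphenyl]-3,5,7-trihydroxy-4H-chromen-4-one (3'-O-benzylquercetin) | O=c1c(O)c(-c2ccc(O)c(OCc3ccccc3)c2)oc2cc(O)cc(O)c12 | intermediate
26 | 3'-O-benzylquercetin 3,4',7-tris(hydrogen sulfate) | O=c1c(OS(=O)(=O)O)c(-c2ccc(OS(=O)(=O)O)c(OCc3ccccc3)c2)oc2cc(OS(=O)(=O)O)cc(O)c12 | intermediate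
27 | quercetin 3,4',7-tris(hydrogen sulfate) | O=c1c(OS(=O)(=O)O)c(-c2ccc(OS(=O)(=O)O)c(O)c2)oc2cc(OS(=O)(=O)O)cc(O)c12 | target

**Step count**

Total: 15 steps. Longest linear sequence: 11 steps (steps 3, 4, 5, 6, 7, 8, 9, 12, 13, 14, 15, from 5-bromo-2-hydroxybenzaldehyde).

**Steps most likely to fail**

Step 12. Two processes may defeat it. Light may be taken up by the 2-aryl-3-alkoxypyranone chromophore, with hydrogen abstraction from the MOM methylene by the excited C4 carbonyl. The ynol ether may lose isobutene by retro-ene reaction before it captures the ketene. The fallback keeps the same bonds but makes the ketene in the dark by known chemistry. It sets out from 13: silver-catalysed Wolff rearrangement in wet solvent (PhCO2Ag, Et3N, THF/H2O, rt, dark; Arndt–Eistert homologation) should give {6-[3-(benzyloxy)-4-(methoxymethoxy)phenyl]-5-(methoxymethoxy)-4-oxo-4H-pyran-2-yl}acetic acid F1. Treatment with 1-chloro-N,N,2-trimethylprop-1-en-1-amine (CH2Cl2, 0 °C, neutral) should give the acetyl chloride F2. Slow addition of Et3N to F2 and excess 19 at 0 °C should release ketene 20 by dehydrochlorination, which 19 captures as cyclobutenone 21. After removal of excess 19, heating in toluene at 80 °C carries 21 through 22 and 23, and the route is rejoined at 24.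

Step 14. Sulfation may stop short at the hydrogen-bonded O3 or spill over to O5, giving mixtures of polar salts that do not separate. The fallback installs the sulfates as neutral diesters that can be chromatographed. It sets out from 25: 2,2,2-trichloroethyl chlorosulfate (3.3 equiv), Et3N, DMAP, THF, 0 °C should give 3'-O-benzylquercetin 3,4',7-tris(2,2,2-trichloroethyl sulfate) F3, purified on silica. Zinc dust with HCO2NH4 in MeOH at rt then removes the three trichloroethyl groups by reductive fragmentation, and the route is rejoined at 26.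

Step 9. Diazomethane may attack the carbonate carbonyl of the mixed anhydride or add as a dipole across the electron-poor pyranone double bond. The fallback builds the diazo group by diazo transfer instead of acylation. It sets out from 11: MeNH(OMe)·HCl, EDC·HCl, iPr2NEt, CH2Cl2 should give the N-methoxy-N-methyl amide F4. MeMgBr in THF at −78 °C should give the 6-acetyl pyranone F5. LiHMDS and CF3CO2CH2CF3 in THF at −78 °C should give the trifluoroacetyl diketone F6, and MsN3, Et3N, H2O in MeCN at rt (detrifluoroacetylative Regitz-type diazo transfer) should return the route at 13.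

**Further compounds**

F1 | step 12 | {6-[3-(benzyloxy)-4-(methoxymethoxy)phenyl]-5-(methoxymethoxy)-4-oxo-4H-pyran-2-yl}acetic acid | OC(=O)Cc1cc(=O)c(OCOC)c(-c2ccc(OCOC)c(OCc3ccccc3)c2)o1
F2 | step 12 | {6-[3-(benzyloxy)-4-(methoxymethoxy)phenyl]-5-(methoxymethoxy)-4-oxo-4H-pyran-2-yl}acetyl chloride | ClC(=O)Cc1cc(=O)c(OCOC)c(-c2ccc(OCOC)c(OCc3ccccc3)c2)o1
F3 | step 14 | 3'-O-benzylquercetin 3,4',7-tris(2,2,2-trichloroethyl sulfate) | O=c1c(OS(=O)(=O)OCC(Cl)(Cl)Cl)c(-c2ccc(OS(=O)(=O)OCC(Cl)(Cl)Cl)c(OCc3ccccc3)c2)oc2cc(OS(=O)(=O)OCC(Cl)(Cl)Cl)cc(O)c12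
F4 | step 9 | 6-[3-(benzyloxy)-4-(methoxymethoxy)phenyl]-N-methoxy-5-(methoxymethoxy)-N-methyl-4-oxo-4H-pyran-2-carboxamide | CON(C)C(=O)c1cc(=O)c(OCOC)c(-c2ccc(OCOC)c(OCc3ccccc3)c2)o1
F5 | step 9 | 6-acetyl-2-[3-(benzyloxy)-4-(methoxymethoxy)phenyl]-3-(methoxymethoxy)-4H-pyran-4-one | CC(=O)c1cc(=O)c(OCOC)c(-c2ccc(OCOC)c(OCc3ccccc3)c2)o1
F6 | step 9 | 1-{6-[3-(benzyloxy)-4-(methoxymethoxy)phenyl]-5-(methoxymethoxy)-4-oxo-4H-pyran-2-yl}-4,4,4-trifluorobutane-1,3-dione | O=C(CC(=O)C(F)(F)F)c1cc(=O)c(OCOC)c(-c2ccc(OCOC)c(OCc3ccccc3)c2)o1
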